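The plan breaks two bonds of the dihydrofuran ring, O1–C2 and C2–C3, which leaves C2 as a lone one-carbon piece. Its only heavy-atom neighbours are O1, C3 and the syringyl ring, so a syringyl-substituted sulfonium ylide can supply it. O1, C7a, C3a and C3 are the oxygen, two ring A carbons and exocyclic carbon of an ortho-quinone methide with the CH2O arm already on C3. One base-mediated (4+1) annulation then forms both bonds, closes the ring and sets C2 and C3. Its precursors are a racemic 2-(1-tosyl-2-silyloxyethyl)phenol carrying the C5 bromine and C7 methoxy group, and an O-pivaloyl syringyl salt of a C2-symmetric chiral thiolane.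

Key step: step 11

Assumption: the (2R,5R)-thiolane is taken to lead to the (2R,3S) series, because its usual shielding model for benzylidene transfer to aldehydes, mapped onto the methide, places the new C–C bond so that C2 becomes R after the inverting closure. The sense has to be proven on the bromide from the key step (anomalous-dispersion X-ray). If it is opposite, the same sequence is run with the thiolane from (2R,5R)-hexane-2,5-diol.

**Ring A fragment**

Step 1
Reactants: 1 5-bromo-2-hydroxy-3-methoxybenzaldehyde
Product: 2 4-bromo-2-methoxy-6-vinylphenol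
Conditions: MePPh3Br (2.5 equiv), KOtBu (2.5 equiv), THF, 0 °C to rt
Reagents that add atoms: methyltriphenylphosphonium bromide, C[P+](c1ccccc1)(c1ccccc1)c1ccccc1.[Br-]
Why: Wittig methylenation, in which the extra equivalent of base only holds the phenol as its potassium salt, is the usual protection-free way from salicylaldehydes to 2-vinylphenols, and the aryl bromide is inert to this non-metallating base.

Step 2
Reactants: 2 4-bromo-2-methoxy-6-vinylphenol
Product: 3 rac-4-bromo-2-(1,2-dihydroxyethyl)-6-methoxyphenol
Conditions: K2OsO4·2H2O (1 mol %), NMO (1.3 equiv), acetone/H2O 4:1, rt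
Reagents that add atoms: N-methylmorpholine N-oxide, C[N+]1([O-])CCOCC1; water, O
Why: Upjohn dihydroxylation of a terminal styrene is fast, the two-electron co-oxidant NMO spares the guaiacol-type phenol, and the carbinol centre is deliberately left racemic because step 11 erases it.

Step 3
Reactants: 3 rac-4-bromo-2-(1,2-dihydroxyethyl)-6-methoxyphenol
Product: 4 rac-4-bromo-2-[2-(tert-butyldiphenylsilyloxy)-1-hydroxyethyl]-6-methoxyphenol
Conditions: TBDPSCl (1.05 equiv), imidazole (2.2 equiv), CH2Cl2/DMF, 0 °C
Reagents that add atoms: tert-butyl(chloro)diphenylsilane, CC(C)(C)[Si](Cl)(c1ccccc1)c1ccccc1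
Why: In this imidazole-promoted silylation the bulky chlorosilane should take the open primary hydroxyl well before the secondary benzylic hydroxyl or the doubly ortho-substituted, hydrogen-bonded phenol, and TBDPS is chosen over a smaller silyl group because it must outlast the sulfinic acid of step 4.

Step 4
Reactants: 4 rac-4-bromo-2-[2-(tert-butyldiphenylsilyloxy)-1-hydroxyethyl]-6-methoxyphenol
Product: 5 rac-4-bromo-2-[2-(tert-butyldiphenylsilyloxy)-1-(4-methylphenylsulfonyl)ethyl]-6-methoxyphenol
Conditions: p-TolSO2H (1.5 equiv), 4 Å MS, CH2Cl2, rt to 35 °C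
Reagents that add atoms: p-toluenesulfinic acid, Cc1ccc(S(=O)O)cc1
Why: In this acid-promoted SN1-type substitution the ortho hydroxyl assists loss of water from the benzylic alcohol and the soft sulfur of the sulfinic acid captures the cation (any kinetic sulfinate ester re-ionises to the more stable sulfone), which is the standard preparation of 2-(1-sulfonylalkyl)phenols and gives a racemic centre that does not matter.

**Syringyl fragment and thiolane**

Step 5
Reactants: 6 syringaldehyde (4-hydroxy-3,5-dimethoxybenzaldehyde)
Product: 7 4-formyl-2,6-dimethoxyphenyl pivalate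
Conditions: PivCl (1.2 equiv), Et3N (1.5 equiv), DMAP (5 mol %), CH2Cl2, 0 °C to rt
Reagents that add atoms: pivaloyl chloride, CC(C)(C)C(=O)Cl
Why: DMAP-catalysed acylation caps the hindered phenol as an ester that weakens the para oxygen donor (so the later benzylic electrophiles do not ionise) and resists borohydride and carbonate in aprotic media.

Step 6
Reactants: 7 4-formyl-2,6-dimethoxyphenyl pivalate
Product: 8 4-(hydroxymethyl)-2,6-dimethoxyphenyl pivalate
Conditions: NaBH4 (0.5 equiv), THF/MeOH, 0 °C
Reagents that add atoms: none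
Why: Borohydride reduction is chemoselective for the aldehyde, since the bulky aryl pivalate is not attacked at 0 °C.

Step 7
Reactants: 8 4-(hydroxymethyl)-2,6-dimethoxyphenyl pivalate
Product: 9 4-(bromomethyl)-2,6-dimethoxyphenyl pivalate
Conditions: PBr3 (0.4 equiv), CH2Cl2, 0 °C
Reagents that add atoms: phosphorus tribromide, BrP(Br)Br
Why: Bromination proceeds through the phosphite ester with SN2 displacement by bromide, and the acyloxy group keeps the benzylic bromide stable enough to isolate.

Step 8
Reactants: 10 (2S,5S)-hexane-2,5-diol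
Product: 11 (2S,5S)-hexane-2,5-diyl dimethanesulfonate
Conditions: MsCl (2.4 equiv), Et3N (3 equiv), CH2Cl2, −20 to 0 °C
Reagents that add atoms: methanesulfonyl chloride, CS(=O)(=O)Cl
Why: Mesylation takes place at oxygen only, so both carbinol configurations are retained.

Step 9
Reactants: 11 (2S,5S)-hexane-2,5-diyl dimethanesulfonate
Product: 12 (2R,5R)-2,5-dimethylthiolane
Conditions: Na2S·9H2O (1.2 equiv), EtOH, rt
Reagents that add atoms: sodium sulfide, [Na+].[Na+].[S-2]
Why: A double SN2 displacement by sulfide, first intermolecular and then 5-exo-tet, inverts each carbon once and so turns the (S,S) dimesylate into the (R,R) trans-thiolane.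

Step 10
Reactants: 9 4-(bromomethyl)-2,6-dimethoxyphenyl pivalate; 12 (2R,5R)-2,5-dimethylthiolane
Product: 13 (2R,5R)-1-(3,5-dimethoxy-4-pivaloyloxybenzyl)-2,5-dimethylthiolan-1-ium tetrafluoroborate
Conditions: AgBF4 (1.0 equiv), CH2Cl2, 0 °C to rt, dark
Reagents that add atoms: silver tetrafluoroborate, [Ag+].F[B-](F)(F)F
Why: SN2 S-alkylation of the hindered sulfide is made irreversible by precipitation of AgBr, the two sulfur lone pairs are equivalent in the C2-symmetric ring so only one salt can form, and the non-nucleophilic anion stops reversion to a benzylating bromide in step 11.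

**Key step and endgame**

Step 11
Reactants: 5 rac-4-bromo-2-[2-(tert-butyldiphenylsilyloxy)-1-(4-methylphenylsulfonyl)ethyl]-6-methoxyphenol; 13 (2R,5R)-1-(3,5-dimethoxy-4-pivaloyloxybenzyl)-2,5-dimethylthiolan-1-ium tetrafluoroborate
Product: 17 (2R,3S)-5-bromo-3-(tert-butyldiphenylsilyloxymethyl)-7-methoxy-2-(3,5-dimethoxy-4-pivaloyloxyphenyl)-2,3-dihydrobenzofuran, via ortho-quinone methide 14 (not isolated), via benzylic sulfonium ylide 15 (not isolated), via anti betaine 16 (not isolated)
Conditions: 13 (1.5 equiv), Cs2CO3 (3.5 equiv), MeCN, 0 °C; 5 in MeCN/CH2Cl2 added over 6 h by syringe pump; then rt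
Reagents that add atoms: none
Why: Cs2CO3 deprotonates the phenol of 5, whose phenoxide expels p-toluenesulfinate by 1,4-elimination to give planar methide 14 (which erases the racemic sulfone carbon), and the same base reversibly deprotonates the benzylic CH2 of 13 to ylide 15, whose carbon adds to the exocyclic methide carbon, forming C2–C3 and restoring the aromaticity of ring A in betaine 16. The phenoxide O1 of 16 then attacks C2 opposite to sulfur and expels neutral thiolane 12, a 5-exo-tet SN2 closure that forms O1–C2 and the dihydrofuran ring. The closest known reaction type is the (4+1) annulation of sulfonium ylides with ortho-quinone methides released by base from 2-(1-sulfonylalkyl)phenols, which gives trans-2,3-dihydrobenzofurans; it is combined here with a semi-stabilised benzylic ylide on a chiral thiolane, a reagent class established for asymmetric benzylidene transfer to aldehydes, so the level of induction on a methide still has to be measured. C2 is governed by the thiolane, since sulfur is not stereogenic, the ylide conformer with the aryl group turned away from the ring is preferred, the methyl group cis to the ylide carbon shields one face, and the configuration is inverted once in the closure. C3 is governed by the relative topicity of the C–C bond formation, the transition state that keeps the syringyl ring away from ring A and the CH2OTBDPS arm giving the anti betaine and hence the trans ring, 3S when C2 is R. The step needs conjugate trapping to outrun tautomerisation of 14 to a 2-(silyloxyvinyl)phenol and O-benzylation of the phenoxide, which should be secured by slow addition of 5 to excess 13 and base, by the expected E geometry of 14 that holds the CH2 hydrogens away from the carbonyl oxygen, by reversible re-addition of sulfinate that stores the methide, and by the BF4 counter-ion and electron-poor O-pivaloyl ring of 13.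

Step 12
Reactants: 17 (2R,3S)-5-bromo-3-(tert-butyldiphenylsilyloxymethyl)-7-methoxy-2-(3,5-dimethoxy-4-pivaloyloxyphenyl)-2,3-dihydrobenzofuran; 18 3,5-diacetoxystyrene (5-vinyl-1,3-phenylene diacetate)
Product: 19 (2R,3S)-5-[(E)-2-(3,5-diacetoxyphenyl)ethenyl]-3-(tert-butyldiphenylsilyloxymethyl)-7-methoxy-2-(3,5-dimethoxy-4-pivaloyloxyphenyl)-2,3-dihydrobenzofuran
Conditions: 18 (1.5 equiv), Pd(OAc)2 (5 mol %), P(o-tol)3 (12 mol %), Et3N (3 equiv), MeCN, 95 °C (sealed tube), argon, dark
Reagents that add atoms: none
Why: In this Mizoroki–Heck reaction zerovalent palladium formed in situ inserts into the C5–Br bond, the aryl group adds to the unsubstituted alkene carbon of 18 and syn β-hydride elimination gives the E-stilbene, while C2 and C3 bear no acidic hydrogen and the esters and silyl ether tolerate triethylamine.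

Step 13
Reactants: 19 (2R,3S)-5-[(E)-2-(3,5-diacetoxyphenyl)ethenyl]-3-(tert-butyldiphenylsilyloxymethyl)-7-methoxy-2-(3,5-dimethoxy-4-pivaloyloxyphenyl)-2,3-dihydrobenzofuran
Product: 20 (2R,3S)-5-[(E)-2-(3,5-diacetoxyphenyl)ethenyl]-3-(hydroxymethyl)-7-methoxy-2-(3,5-dimethoxy-4-pivaloyloxyphenyl)-2,3-dihydrobenzofuran
Conditions: HF·pyridine, pyridine, THF, 0 °C to rt (plastic vessel)
Reagents that add atoms: none
Why: Formation of the strong Si–F bond drives cleavage of the primary TBDPS ether, and the buffered non-basic medium leaves the three aryl esters, the stilbene and both stereocentres untouched, so 20 can be purified as a neutral compound.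

Step 14
Reactants: 20 (2R,3S)-5-[(E)-2-(3,5-diacetoxyphenyl)ethenyl]-3-(hydroxymethyl)-7-methoxy-2-(3,5-dimethoxy-4-pivaloyloxyphenyl)-2,3-dihydrobenzofuran
Product: 21 gnetucleistol F, 5-[(E)-2-[(2R,3S)-2-(4-hydroxy-3,5-dimethoxyphenyl)-3-(hydroxymethyl)-7-methoxy-2,3-dihydrobenzofuran-5-yl]ethenyl]benzene-1,3-diol
Conditions: K2CO3 (4 equiv), degassed MeOH, rt to 40 °C, argon, dark; aq. NH4Cl
Reagents that add atoms: none
Why: In this base-mediated transesterification the aryl esters are activated acyl donors, so the two acetates should go quickly and the hindered pivalate more slowly, and near room temperature the dihydrobenzofuran ring stays closed, so C2 and C3 are preserved.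

**Compound list**

1 | 5-bromo-2-hydroxy-3-methoxybenzaldehyde | COc1cc(Br)cc(C=O)c1O | starting material
2 | 4-bromo-2-methoxy-6-vinylphenol | COc1cc(Br)cc(C=C)c1O | intermediate
3 | rac-4-bromo-2-(1,2-dihydroxyethyl)-6-methoxyphenol | COc1cc(Br)cc(C(O)CO)c1O | intermediate
4 | rac-4-bromo-2-[2-(tert-butyldiphenylsilyloxy)-1-hydroxyethyl]-6-methoxyphenol | COc1cc(Br)cc(C(O)CO[Si](c2ccccc2)(c2ccccc2)C(C)(C)C)c1O | intermediate
5 | rac-4-bromo-2-[2-(tert-butyldiphenylsilyloxy)-1-(4-methylphenylsulfonyl)ethyl]-6-methoxyphenol | COc1cc(Br)cc(C(CO[Si](c2ccccc2)(c2ccccc2)C(C)(C)C)S(=O)(=O)c2ccc(C)cc2)c1O | intermediate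
6 | syringaldehyde | COc1cc(C=O)cc(OC)c1O | starting material
7 | 4-formyl-2,6-dimethoxyphenyl pivalate | COc1cc(C=O)cc(OC)c1OC(=O)C(C)(C)C | intermediate
8 | 4-(hydroxymethyl)-2,6-dimethoxyphenyl pivalate | COc1cc(CO)cc(OC)c1OC(=O)C(C)(C)C | intermediate
9 | 4-(bromomethyl)-2,6-dimethoxyphenyl pivalate | COc1cc(CBr)cc(OC)c1OC(=O)C(C)(C)C | intermediate
10 | (2S,5S)-hexane-2,5-diol | C[C@H](O)CC[C@H](C)O | starting material
11 | (2S,5S)-hexane-2,5-diyl dimethanesulfonate | C[C@H](OS(C)(=O)=O)CC[C@H](C)OS(C)(=O)=O | intermediate
12 | (2R,5R)-2,5-dimethylthiolane | C[C@@H]1CC[C@@H](C)S1 | intermediate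
13 | (2R,5R)-1-(3,5-dimethoxy-4-pivaloyloxybenzyl)-2,5-dimethylthiolan-1-ium tetrafluoroborate | C[C@@H]1CC[C@@H](C)[S+]1Cc1cc(OC)c(OC(=O)C(C)(C)C)c(OC)c1.F[B-](F)(F)F | intermediate
14 | ortho-quinone methide, (6E)-4-bromo-6-[2-(tert-butyldiphenylsilyloxy)ethylidene]-2-methoxycyclohexa-2,4-dien-1-one (not isolated) | COC1=CC(Br)=C/C(=C\CO[Si](c2ccccc2)(c2ccccc2)C(C)(C)C)C1=O | intermediate
15 | benzylic sulfonium ylide of 13, (2R,5R)-thiolanium 3,5-dimethoxy-4-pivaloyloxybenzylide (not isolated) | C[C@@H]1CC[C@@H](C)[S+]1[CH-]c1cc(OC)c(OC(=O)C(C)(C)C)c(OC)c1 | intermediate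
16 | anti betaine, ring A phenoxide with C3 (S) bonded to the sulfonium-bearing carbon (S, the future C2) (not isolated) | COc1cc([C@H]([C@H](CO[Si](c2ccccc2)(c2ccccc2)C(C)(C)C)c2cc(Br)cc(OC)c2[O-])[S+]2[C@H](C)CC[C@H]2C)cc(OC)c1OC(=O)C(C)(C)C | intermediate
17 | (2R,3S)-5-bromo-3-(tert-butyldiphenylsilyloxymethyl)-7-methoxy-2-(3,5-dimethoxy-4-pivaloyloxyphenyl)-2,3-dihydrobenzofuran (trans) | COc1cc([C@@H]2Oc3c(OC)cc(Br)cc3[C@H]2CO[Si](c2ccccc2)(c2ccccc2)C(C)(C)C)cc(OC)c1OC(=O)C(C)(C)C | intermediate
18 | 3,5-diacetoxystyrene | C=Cc1cc(OC(C)=O)cc(OC(C)=O)c1 | starting material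
19 | (2R,3S)-5-[(E)-2-(3,5-diacetoxyphenyl)ethenyl]-3-(tert-butyldiphenylsilyloxymethyl)-7-methoxy-2-(3,5-dimethoxy-4-pivaloyloxyphenyl)-2,3-dihydrobenzofuran | COc1cc([C@@H]2Oc3c(OC)cc(/C=C/c4cc(OC(C)=O)cc(OC(C)=O)c4)cc3[C@H]2CO[Si](c2ccccc2)(c2ccccc2)C(C)(C)C)cc(OC)c1OC(=O)C(C)(C)C | intermediate
20 | (2R,3S)-5-[(E)-2-(3,5-diacetoxyphenyl)ethenyl]-3-(hydroxymethyl)-7-methoxy-2-(3,5-dimethoxy-4-pivaloyloxyphenyl)-2,3-dihydrobenzofuran | COc1cc([C@@H]2Oc3c(OC)cc(/C=C/c4cc(OC(C)=O)cc(OC(C)=O)c4)cc3[C@H]2CO)cc(OC)c1OC(=O)C(C)(C)C | intermediate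
21 | gnetucleistol F, (2R,3S), E-stilbene | COc1cc([C@@H]2Oc3c(OC)cc(/C=C/c4cc(O)cc(O)c4)cc3[C@H]2CO)cc(OC)c1O | target

**Step count**

Total step count: 14. Longest linear sequence: 8 steps (steps 1, 2, 3, 4, 11, 12, 13, 14). The line from syringaldehyde through steps 5, 6, 7, 10, 11, 12, 13, 14 is equally long.

**Steps most likely to fail**

1. Step 11. The ylide and methide faces may be discriminated poorly, so the trans ring would form without sufficient enantiomeric purity. The fallback gives up reagent control and resolves through covalent diastereomers.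
   - It sets out from 17. HF·pyridine in THF frees the bromo alcohol F1.
   - Esterification with (S)-2-methoxy-2-phenylacetic acid (EDC·HCl, DMAP, CH2Cl2, 0 °C) gives the (2R,3S) mandelate ester F2 beside the (2S,3R) mandelate ester F3. F3 is removed by chromatography or crystallisation.
   - F2 is coupled with 18 under the conditions of step 12 to give the stilbene mandelate F4.
   - The K2CO3 methanolysis of step 14 removes all four esters at once, which rejoins the route at 21.

2. Step 4. The β-silyloxy group and the bromine deactivate the benzylic alcohol inductively, so ionisation may be sluggish. That would give time for acid-induced loss of the silyl ether or a 1,2-hydride shift towards an arylacetaldehyde. The fallback reverses the order of events so that no acid-labile group meets the acid.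
   - It sets out from 3. TolSO2Na in HCO2H/H2O (rt to 40 °C) substitutes the benzylic hydroxyl of the unprotected triol and gives the hydroxy sulfone F5.
   - TBDPSCl/imidazole in CH2Cl2 at 0 °C then silylates its primary hydroxyl, which comes back to the route at 5.

3. Step 12. Oxidative addition of the electron-rich C5 bromide may be slow at temperatures the acetates tolerate, and arylation at the internal alkene carbon may erode regioselectivity. The fallback replaces the Heck reaction with a Suzuki–Miyaura coupling of a preformed E-alkenyl boronate, which fixes both regiochemistry and geometry beforehand.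
   - It sets out from 18. Cross-metathesis with vinylboronic acid pinacol ester gives the E-styrylboronate F6 (second-generation Grubbs catalyst, RuCl2(PCy3)(H2IMes)(=CHPh), CH2Cl2, 40 °C).
   - F6 is coupled with 17 (Pd(OAc)2, SPhos, K3PO4, THF with a little water, 50 °C), which comes back to the route at 19.

Further compounds
F1 | step 11 | bromo alcohol, (2R,3S)-5-bromo-3-(hydroxymethyl)-7-methoxy-2-(3,5-dimethoxy-4-pivaloyloxyphenyl)-2,3-dihydrobenzofuran | COc1cc([C@@H]2Oc3c(OC)cc(Br)cc3[C@H]2CO)cc(OC)c1OC(=O)C(C)(C)C
F2 | step 11 | (2R,3S) mandelate ester, (S)-2-methoxy-2-phenylacetate of F1 | COc1cc([C@@H]2Oc3c(OC)cc(Br)cc3[C@H]2COC(=O)[C@@H](OC)c2ccccc2)cc(OC)c1OC(=O)C(C)(C)C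
F3 | step 11 | (2S,3R) mandelate ester, (S)-2-methoxy-2-phenylacetate of the antipode of F1 | COc1cc([C@H]2Oc3c(OC)cc(Br)cc3[C@@H]2COC(=O)[C@@H](OC)c2ccccc2)cc(OC)c1OC(=O)C(C)(C)C
F4 | step 11 | stilbene mandelate, Heck product of F2 with 18 | COc1cc([C@@H]2Oc3c(OC)cc(/C=C/c4cc(OC(C)=O)cc(OC(C)=O)c4)cc3[C@H]2COC(=O)[C@@H](OC)c2ccccc2)cc(OC)c1OC(=O)C(C)(C)C
F5 | step 4 | hydroxy sulfone, rac-4-bromo-2-[2-hydroxy-1-(4-methylphenylsulfonyl)ethyl]-6-methoxyphenol | COc1cc(Br)cc(C(CO)S(=O)(=O)c2ccc(C)cc2)c1O
F6 | step 12 | E-styrylboronate, 5-[(E)-2-(4,4,5,5-tetramethyl-1,3,2-dioxaborolan-2-yl)ethenyl]-1,3-phenylene diacetate | CC(=O)Oc1cc(/C=C/B2OC(C)(C)C(C)(C)O2)cc(OC(C)=O)c1
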